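Abietane numbering (C1–C20) is used for all ring-fused compounds; compound numbers are those of the steps and the compound list.

## Analysis of the target

Target 31 is the 16-acetate of the abietane catechol lactone carnosol. It has a trans-fused decalin (rings A and B) with a gem-dimethyl group on C4 and an aromatic ring C with hydroxyl groups on C11 and C12. A δ-lactone ties the C20 carboxyl carbon on C10 to the benzylic oxygen on C7, which locks ring B into a bicyclo[2.2.2]octane.

Three of the four stereocentres sit in the ring system. C10 (R) is quaternary and C5 (S) carries its hydrogen anti to C20. C7 (S) can only hold its oxygen on the C20 face once the lactone is closed, so it follows from C10, and only the C5/C10 pair has to be built deliberately. The fourth centre, C15 (S) in the 1-acetoxyprop-2-yl chain on C13, is remote from the others and needs its own source.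

The sensitive groups are:
- the catechol, which oxidizes to the ortho-quinone and on to quinone methides;
- the benzylic lactone C7–O bond, para to the C12 hydroxyl, which ionizes and is open to hydrogenolysis;
- the primary acetate, which must stay distinct from two phenols.

The synthesis is hard because C10 is quaternary, carboxyl-bearing and 1,3-diaxial to a C4 methyl group, and because three different substituents must be placed on the contiguous arene carbons C11, C12 and C13 without loss of C15.

The strategy rests on one feature. Ring C (C8, C9, C11, C12, C13, C14), with oxygen on C12 and the chain on C13, is the dehydrogenated adduct of a 2-silyloxy-3-alkylbuta-1,3-diene to the C8–C9 double bond of a ready-made A/B decalin enone.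

## Retrosynthetic reasoning

**C11–O.** The first bond cut is C11–O of 31, which leads to the monophenol lactone 29. The catechol is the most fragile part of the molecule, so it is made last. C11 is the only free position ortho to the C12 hydroxyl, so an ortho-oxygenation of 29 through quinone 30 has a single site to choose. Because 29 already carries the acetate, nothing follows this step.

**Lactone C20–O.** Opening the lactone of 29 at the acyl–oxygen bond gives the 7β-hydroxy ester 28 and, one oxidation level higher, the aryl ketone 27. The forward reaction only has to bring a C7 oxygen next to the C20 ester. The para-hydroxybenzylic position ionizes easily and the cation can only be captured on the C20 face, so either C7 epimer of 28 leads to 29.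

**Unsaturation of ring C.** The phenol of 27 is taken back by two dehydrogenations to the enedione 26 and then to the cyclohexene silyl enol ether 25. This trades an arene, which is hard to substitute at three neighbouring positions, for a ring that a cycloaddition can assemble with oxygen and the side chain already in place. The forward steps must remove four hydrogens from C8, C9, C11 and C14 and leave the C15 hydrogen alone.

**C9–C11 and C8–C14 (key disconnection).** Cutting these two bonds of 25 gives the trans-fused enone ester 15 and the chiral 2-silyloxydiene 24. The cut is made here for three reasons: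
- it separates the molecule into a fragment holding C5 and C10 and a fragment holding C15;
- the silyloxy group fixes which end of the diene bonds to C9;
- the two new sp3 centres disappear on aromatization, so no facial control is required.

The forward reaction has to form a bond to a β-carbon that is flanked by the quaternary C10.

**Diene 24.** The silyl enol ether of 24 comes from the α-methylene ketone 23. Its C12–C13 bond is cut to the vinyl triflate 21 and an acetyl anion equivalent; the non-isolated ethoxy diene 22 is the link between them. Triflate 21 comes through 20 from the methyl ketone 19 by enolization at the methyl group, which leaves the adjacent stereocentre alone. Ketone 19 comes through amide 18 and silyl ether 17 from the hydroxy ester 16, whose stereocentre becomes C15.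

The C16 oxygen is changed from silyl ether to acetate at the triflate stage (20 to 21). A benzyl ether carried to the end would need hydrogenolysis next to the benzylic lactone, followed by an acetylation that spares two phenols.

**Ring B of 15 (C8–C9).** The enone double bond is cut by an aldol condensation to the keto aldehyde 14, which is released from the ketal aldehyde 13. The aldehyde carbon of 13 is one of the two ester groups of the ketal diester 12, the protected form of the keto diester 11. The forward sequence must reduce the ester trans to the C5 side chain, because that choice decides the trans ring fusion.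

**Ring A (C5–C10).** Cutting C5–C10 of 11 gives the acyclic malonate enone 10. The bond is formed by a six-membered Michael ring closure onto the enone β-carbon, and this is the one step of the A/B fragment that needs an external source of chirality. C10 is not yet a stereocentre in 11, so only C5 has to be controlled.

**The chain.** Enone 10 is cut at C5=C6 to aldehyde 8 and the stabilized ylide 9. The Michael acceptor is introduced last and under neutral conditions, so that no base-mediated racemic ring closure can run ahead of the catalyst. Aldehyde 8 comes from acetal 7, made from malonate 6 and the chloro acetal 5. Acetal 5 comes through aldehyde 4 from nitrile 3, the alkylation product of 1 with 2.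

## Alternatives that were turned down

**Alternative 1: pyranone–alkyne cycloaddition.**
- Disconnection: C8–C9 and C13–C14 of the arene are cut, with carbon dioxide as the fragment lost in the forward direction.
- Forward key step: precursor A1 is a ring A δ-lactone (C20–O–C7 already closed) with a 4-methoxy-2-pyranon-6-yl group on C10 and an ethynyl group on C7. On heating, the pyranone adds the alkyne, carbon dioxide leaves, and the anisole A2 forms with ring B closed and ring C aromatic.
- For it: ring C appears at the arene oxidation level, so no dehydrogenation is needed. C5, C7 and C10 and the lactone are settled before the key step. The reaction is intramolecular, so there is no regiochemical choice and no intermolecular attack on a neopentyl carbon. On these points it is stronger than the chosen route.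
- Against it: A2 has neither the C13 side chain nor the C11 oxygen. The chain would have to be attached to the arene afterwards and C15 created there by an asymmetric reaction. An aryl methyl ether would have to be cleaved next to an acetate and a benzylic lactone. A1 needs a quaternary carbon that carries both a pyranone and the lactone carbonyl, and its transition state must bridge C7 and C10 across the boat lactone at high temperature, where the propargylic lactone C–O bond can eliminate.
- Comparison: the chosen strategy brings the C12 oxygen, the C13 branch and C15 in the ring-forming step itself and keeps every phenol free of ether protection.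

**Alternative 2: benzopyranone intramolecular Diels–Alder.**
- Disconnection: C5–C10 and C6–C7 are cut.
- Forward key step: the ortho-formyl arylacetic acid A3 is cyclodehydrated in a hot carboxylic anhydride to the 2-benzopyran-3-one A4. Its diene (C10 and C7 termini) adds the tethered vinyl group to give A5, in which rings A and B and the bridging lactone are formed at once.
- For it: two rings, the lactone bridge and the centres C5, C7 and C10 arise in one step from an arene that already carries every substituent including C15. No aromatization is needed and A5 is very close to the target. In ring-forming economy it is stronger than the chosen route.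
- Against it: A5 carries a 3-silyloxy group that the target lacks. It is there to relay absolute configuration to the tether, and it would have to be removed at a hindered secondary carbon next to the gem-dimethyl group. The C5/C10 relationship depends on the tether conformation in an unactivated, neopentyl-substituted dienophile and is not secured by any rule. The catechol is held as a dimethyl ether, so the last steps would be a double demethylation next to an acetate and an ionizable benzylic lactone. The pentasubstituted arene A3 is a long linear construction.
- Comparison: the chosen route sets the absolute configuration of the ring system catalytically with no stereocentre to erase, and creates the catechol under mild oxidative conditions without ether cleavage.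

**Alternative 3: Ireland–Claisen ring contraction.**
- Disconnection: C5–C10 is the bond formed, at the cost of the O–C7 bond.
- Forward key step: the alkenyl isochromanone A6 is enolized and silylated to the silyl ketene acetal A7. This rearranges through a boat transition state to the dihydronaphthalene acid A8, which has allyl and carboxyl on C10 and a 2-methylbut-3-en-2-yl group on C5.
- For it: the quaternary C10 and C5 are formed together with chirality transfer from C7, a centre that is easy to make by asymmetric reduction or addition. The arene is prebuilt. The stereochemical link between C5 and C10 is mechanistically tighter than the diastereotopic ester choice of the chosen route.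
- Against it: the rearrangement consumes the C7 oxygen, which must be put back by benzylic oxidation before the lactone can form. Ring A still has to be closed by metathesis onto a quaternary allylic alkene and then hydrogenated, with a benzyl ether present. The catechol again ends as a dimethyl ether. The sequence after the key step is therefore longer than its elegance suggests.
- Comparison: the chosen strategy keeps the C7 oxygen from the enone onwards and reaches the target without aryl ether cleavage or hydrogenation steps.

Key step: step 17

Remark on the chemistry: the quinine-derived primary amine in step 7 is assumed to give the (S) adduct 11; if it gives the antipode, the quinidine-derived pseudo-enantiomer is used under the same conditions.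

Remark on the chemistry: 28 is drawn as the 7β alcohol expected from axial hydride delivery; the 7α epimer would converge on 29 in step 21.

## Route

Step 1
Reactants: 1 isobutyronitrile; 2 1-bromo-3-chloropropane
Product: 3 5-chloro-2,2-dimethylpentanenitrile
Conditions: LiN(iPr)2 (1.05 equiv), THF, −78 °C; then 2, −78 °C → rt
Reagents that add atoms: none
Why: α-Alkylation of a lithiated nitrile; bromide is displaced much faster than chloride, so the chloropropyl chain and the future C4 with both methyl groups are installed in one operation.

Step 2
Reactants: 3 5-chloro-2,2-dimethylpentanenitrile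
Product: 4 5-chloro-2,2-dimethylpentanal
Conditions: iBu2AlH (1.2 equiv), CH2Cl2, −78 → 0 °C; then 1 M aq. HCl
Reagents that add atoms: water, O
Why: Partial reduction of a nitrile; the N-aluminio imine is not reduced further and is hydrolysed on work-up, and the aldehyde has no α-hydrogen, so it cannot enolize or self-condense.

Step 3
Reactants: 4 5-chloro-2,2-dimethylpentanal
Product: 5 2-(5-chloro-2-methylpentan-2-yl)-1,3-dioxolane
Conditions: HOCH2CH2OH (3 equiv), TsOH·H2O (cat.), benzene, reflux, azeotropic removal of water
Reagents that add atoms: ethylene glycol, OCCO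
Why: Acid-catalysed acetalization; the acetal masks the aldehyde against the malonate anion of the next step, which could otherwise add to it.

Step 4
Reactants: 5 2-(5-chloro-2-methylpentan-2-yl)-1,3-dioxolane; 6 dimethyl malonate
Product: 7 dimethyl 2-[4-(1,3-dioxolan-2-yl)-4-methylpentyl]propanedioate
Conditions: 6 (3 equiv), NaH (2.5 equiv), NaI (0.2 equiv), DMF, 80 °C
Reagents that add atoms: none
Why: Malonate alkylation (SN2) of a primary chloride under iodide catalysis, with excess malonate against dialkylation; the malonate is attached before any Michael acceptor exists, so the basic conditions cannot trigger a racemic ring closure.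

Step 5
Reactants: 7 dimethyl 2-[4-(1,3-dioxolan-2-yl)-4-methylpentyl]propanedioate
Product: 8 dimethyl 2-(4,4-dimethyl-5-oxopentyl)propanedioate
Conditions: 2 M aq. HCl, THF, 45 °C
Reagents that add atoms: water, O
Why: Acetal hydrolysis; the methyl esters survive dilute acid, and without base the malonate does not add to the non-enolizable aldehyde.

Step 6
Reactants: 8 dimethyl 2-(4,4-dimethyl-5-oxopentyl)propanedioate; 9 1-(triphenylphosphoranylidene)propan-2-one
Product: 10 dimethyl 2-[(5E)-4,4-dimethyl-7-oxooct-5-en-1-yl]propanedioate
Conditions: 9 (1.5 equiv), toluene, 90 °C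
Reagents that add atoms: none
Why: Wittig olefination with a stabilized ylide gives the E enone; the ylide is too weak a base to deprotonate the malonate appreciably, so the acceptor is assembled without ring closure, and any cyclized material would be a different, separable compound.

Step 7
Reactants: 10 dimethyl 2-[(5E)-4,4-dimethyl-7-oxooct-5-en-1-yl]propanedioate
Product: 11 dimethyl (2S)-3,3-dimethyl-2-(2-oxopropyl)cyclohexane-1,1-dicarboxylate
Conditions: 9-amino-9-deoxy-epi-quinine (20 mol %), 2-nitrobenzoic acid (40 mol %), toluene, 40 °C
Reagents that add atoms: none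
Why: Intramolecular Michael addition under iminium catalysis, the reaction type of primary-amine-catalysed additions of malonates to enones: the amine condenses with the methyl ketone, the quinuclidine nitrogen holds the malonate, and C10 adds 6-exo-trig to C5 through a chair-like transition state with the iminium-bearing vinyl group equatorial, helped by the gem-dimethyl group. The catalyst sets C5 (S), the only centre of the A/B fragment not derived from another one.

Step 8
Reactants: 11 dimethyl (2S)-3,3-dimethyl-2-(2-oxopropyl)cyclohexane-1,1-dicarboxylate
Product: 12 dimethyl (2S)-3,3-dimethyl-2-[(2-methyl-1,3-dioxolan-2-yl)methyl]cyclohexane-1,1-dicarboxylate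
Conditions: Me3SiOCH2CH2OSiMe3 (1.5 equiv), TMSOTf (5 mol %), CH2Cl2, −78 → −20 °C; pyridine quench
Reagents that add atoms: 1,2-bis(trimethylsilyloxy)ethane, C[Si](C)(C)OCCO[Si](C)(C)C
Why: Aprotic ketalization of an unhindered methyl ketone; the ketone must be masked because hydride would attack it before either ester, and the conditions avoid ester exchange.

Step 9
Reactants: 12 dimethyl (2S)-3,3-dimethyl-2-[(2-methyl-1,3-dioxolan-2-yl)methyl]cyclohexane-1,1-dicarboxylate
Product: 13 methyl (1R,2S)-1-formyl-3,3-dimethyl-2-[(2-methyl-1,3-dioxolan-2-yl)methyl]cyclohexane-1-carboxylate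
Conditions: iBu2AlH (1.2 equiv), toluene/CH2Cl2, −78 °C; MeOH quench, aq. potassium sodium tartrate
Reagents that add atoms: none
Why: Half-reduction of a geminal diester; the aluminium hemiacetal is held as a chelate with the second ester and gives the aldehyde only on work-up. The ester trans to the C5 side chain is the more accessible one (the cis ester is screened by the branched chain and, in the chair with that chain equatorial, is axial and syn to a C4 methyl), so the formyl group (future C9) ends trans to the chain and C10 becomes R.

Step 10
Reactants: 13 methyl (1R,2S)-1-formyl-3,3-dimethyl-2-[(2-methyl-1,3-dioxolan-2-yl)methyl]cyclohexane-1-carboxylate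
Product: 15 methyl (4aS,8aS)-8,8-dimethyl-2-oxo-2,5,6,7,8,8a-hexahydronaphthalene-4a(1H)-carboxylate (trans-fused A/B enone; abietane C7 ketone and C8–C9 alkene and C10 ester), via keto aldehyde 14 (not isolated)
Conditions: TsOH·H2O (0.2 equiv), THF/H2O 5:1, 50 °C; then benzene, reflux, azeotropic removal of water
Reagents that add atoms: water, O
Why: Ketal hydrolysis followed by acid-catalysed intramolecular aldol condensation; the aldehyde has no α-hydrogen, only attack of the ketone methyl carbon (C8) gives a six-membered ring, and dehydration gives the C8–C9 enone. Formyl and side chain are trans on ring A, so the fusion is trans; no stereocentre is touched.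

Step 11
Reactants: 16 methyl (R)-3-hydroxy-2-methylpropanoate
Product: 17 methyl (R)-3-[(tert-butyldimethylsilyl)oxy]-2-methylpropanoate
Conditions: TBSCl (1.1 equiv), imidazole (1.5 equiv), CH2Cl2, 0 °C → rt
Reagents that add atoms: tert-butyldimethylsilyl chloride, CC(C)(C)[Si](C)(C)Cl
Why: Silylation of a primary alcohol; the ether survives the organomagnesium and amide-base steps that an acetate would not.

Step 12
Reactants: 17 methyl (R)-3-[(tert-butyldimethylsilyl)oxy]-2-methylpropanoate
Product: 19 (R)-4-[(tert-butyldimethylsilyl)oxy]-3-methylbutan-2-one, via N-methoxy-N-methyl amide 18 (not isolated)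
Conditions: MeNH(OMe)·HCl (1.5 equiv), iPrMgCl (3.0 equiv), THF, −20 °C; then MeMgBr (2.5 equiv), 0 °C; aq. NH4Cl
Reagents that add atoms: N,O-dimethylhydroxylamine hydrochloride, CNOC.Cl (atoms kept in 18 only); methylmagnesium bromide, C[Mg]Br
Why: Magnesium amide aminolysis of the ester, then Grignard addition to the N-methoxy-N-methyl amide, whose chelated tetrahedral adduct stops at the ketone; the low temperature keeps the α-stereocentre intact (18 can be isolated if needed).

Step 13
Reactants: 19 (R)-4-[(tert-butyldimethylsilyl)oxy]-3-methylbutan-2-one
Product: 20 (R)-4-[(tert-butyldimethylsilyl)oxy]-3-methylbut-1-en-2-yl trifluoromethanesulfonate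
Conditions: KN(SiMe3)2 (1.1 equiv), THF, −78 °C; then PhNTf2 (1.15 equiv), −78 → 0 °C; aq. NaHCO3
Reagents that add atoms: N-phenylbis(trifluoromethanesulfonimide), O=S(=O)(N(c1ccccc1)S(=O)(=O)C(F)(F)F)C(F)(F)F
Why: Kinetic enolate formation at the methyl group and O-triflation; the hindered base removes a methyl proton, not the methine proton, so the stereocentre is not enolized and the β-silyloxy group is not eliminated.

Step 14
Reactants: 20 (R)-4-[(tert-butyldimethylsilyl)oxy]-3-methylbut-1-en-2-yl trifluoromethanesulfonate
Product: 21 (R)-2-methyl-3-{[(trifluoromethyl)sulfonyl]oxy}but-3-en-1-yl acetate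
Conditions: Ac2O (3 equiv), Cu(OTf)2 (5 mol %), CH2Cl2, rt
Reagents that add atoms: acetic anhydride, CC(=O)OC(C)=O
Why: Lewis-acid-catalysed exchange of a primary silyl ether for an acetate; only the Si–O bond is broken, the vinyl triflate is inert, and from here on no strong base or nucleophile is used, so the acetate can be carried to the target.

Step 15
Reactants: 21 (R)-2-methyl-3-{[(trifluoromethyl)sulfonyl]oxy}but-3-en-1-yl acetate
Product: 23 (S)-2-methyl-3-methylidene-4-oxopentyl acetate, via ethoxy diene 22 (not isolated)
Conditions: Bu3Sn(C(OEt)=CH2) (1.2 equiv), Pd(PPh3)4 (5 mol %), LiCl (3 equiv), THF, 65 °C; then 1 M aq. HCl, rt, 15 min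
Reagents that add atoms: tributyl(1-ethoxyvinyl)stannane, CCCC[Sn](CCCC)(CCCC)C(=C)OCC; water, O
Why: Stille coupling of a vinyl triflate with an acetyl anion equivalent forms C12–C13; brief acid hydrolysis of the enol ether gives the α-methylene ketone. The stereocentre is only a spectator (the descriptor changes to S by priority), and 23 is used at once because α-methylene ketones dimerize on standing.

Step 16
Reactants: 23 (S)-2-methyl-3-methylidene-4-oxopentyl acetate
Product: 24 (S)-4-[(tert-butyldimethylsilyl)oxy]-2-methyl-3-methylidenepent-4-en-1-yl acetate
Conditions: TBSOTf (1.2 equiv), Et3N (2 equiv), CH2Cl2, 0 °C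
Reagents that add atoms: tert-butyldimethylsilyl trifluoromethanesulfonate, CC(C)(C)[Si](C)(C)OS(=O)(=O)C(F)(F)F
Why: Silyl enol ether formation from an enone; the O-silylated cation can only lose a proton from the methyl group, which gives the cross-conjugated 2-silyloxydiene, and the acetate is not silylated under these conditions.

Step 17
Reactants: 15 methyl (4aS,8aS)-8,8-dimethyl-2-oxo-2,5,6,7,8,8a-hexahydronaphthalene-4a(1H)-carboxylate; 24 (S)-4-[(tert-butyldimethylsilyl)oxy]-2-methyl-3-methylidenepent-4-en-1-yl acetate
Product: 25 methyl (5α,8β,9β,15S)-16-acetoxy-12-[(tert-butyldimethylsilyl)oxy]-7-oxoabiet-12-en-20-oate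
Conditions: 24 (2 equiv), Tf2NH (10 mol %), CH2Cl2, −78 → −40 °C; Et3N quench
Reagents that add atoms: none
Why: Tf2NH protodesilylates a little of 24 to give TBSNTf2, the actual Lewis acid, which silylates the C7 carbonyl of 15; the diene terminus C11 then bonds to the β-carbon C9 and C14 closes onto C8, in one asynchronous [4+2] event or as a Mukaiyama–Michael addition followed by ring closure, and silyl transfer to the new enol ether oxygen regenerates the catalyst. The closest known reaction type is the triflimide-catalysed Diels–Alder reaction of 4,4-disubstituted cyclohex-2-enones with 2-silyloxybutadienes, of which this is a direct case. Ring C closes as a six-membered ring by [4+2] cycloaddition (in the stepwise limit, by attack of the C8 silyl enol ether carbon on the C12–C14 siloxyallyl cation). The new centres C8 and C9 arise by suprafacial addition to the enone face opposite the axial C10 ester (8β-H, 9β-H); both are erased in steps 18 and 19, so neither facial nor endo selectivity is needed. The step needs regiochemistry, and the silyloxy group secures it: as the stronger donor it makes C11 the nucleophilic terminus, so the C12 oxygen ends para to the C7 acyl carbon across ring C and the branch sits on C13. C15 is outside the reacting π system and is carried through unchanged, and the acetate is too weak a nucleophile to intercept the cationic intermediate through a seven-membered ring.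

Step 18
Reactants: 25 methyl (5α,8β,9β,15S)-16-acetoxy-12-[(tert-butyldimethylsilyl)oxy]-7-oxoabiet-12-en-20-oate
Product: 26 methyl (5α,8β,9β,15S)-16-acetoxy-7,12-dioxoabiet-13-en-20-oate
Conditions: Pd(OAc)2 (1.1 equiv), MeCN, rt → 40 °C
Reagents that add atoms: none
Why: Saegusa–Ito oxidation; the palladium enolate at C13 should lose the syn ring hydrogen on C14, as 2-alkyl-1-silyloxycyclohexenes normally give 2-alkylcyclohex-2-enones. Allylic strain with the C12 oxygen keeps the C15–H bond in the enolate plane, away from palladium, so C15 should stay untouched.

Step 19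
Reactants: 26 methyl (5α,8β,9β,15S)-16-acetoxy-7,12-dioxoabiet-13-en-20-oate
Product: 27 methyl (15S)-16-acetoxy-12-hydroxy-7-oxoabieta-8,11,13-trien-20-oate
Conditions: DDQ (1.2 equiv), 1,4-dioxane, rt → 60 °C
Reagents that add atoms: none
Why: Dehydrogenation of an enone to a phenol; the C8 hydrogen is α to the C7 ketone and γ to the enone, so 26 enolizes to a cyclohexadienol from which DDQ takes hydride at C9 or C11 to give the arene. C15 is not part of this conjugated system, and C8 and C9 become planar.

Step 20
Reactants: 27 methyl (15S)-16-acetoxy-12-hydroxy-7-oxoabieta-8,11,13-trien-20-oate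
Product: 28 methyl (7β,15S)-16-acetoxy-7,12-dihydroxyabieta-8,11,13-trien-20-oate
Conditions: NaBH4 (2 equiv), CeCl3·7H2O (1.2 equiv), MeOH/THF, −20 → 0 °C
Reagents that add atoms: none
Why: Luche-type 1,2-reduction of the aryl ketone; CeCl3 activates a carbonyl that the para phenol deactivates, and hydride is delivered axially from the α face, anti to the axial C20 ester, to give the 7β alcohol (7S). The acetate and the hindered C20 ester are not reduced at this temperature.

Step 21
Reactants: 28 methyl (7β,15S)-16-acetoxy-7,12-dihydroxyabieta-8,11,13-trien-20-oate
Product: 29 (15S)-16-acetoxy-12-hydroxyabieta-8,11,13-trien-20,7β-olide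
Conditions: TsOH·H2O (10 mol %), toluene, 70 °C, 5 Å molecular sieves
Reagents that add atoms: none
Why: Acid-catalysed lactonization; the 7β hydroxyl attacks the C20 ester through the boat form of ring B with loss of methanol. Any 7α epimer ionizes to the para-hydroxybenzylic cation, which can only be captured by the C20 carbonyl oxygen on the β face, so both epimers converge and C7 ends S.

Step 22
Reactants: 29 (15S)-16-acetoxy-12-hydroxyabieta-8,11,13-trien-20,7β-olide
Product: 31 (15S)-16-acetoxy-11,12-dihydroxyabieta-8,11,13-trien-20,7β-olide (target; lactone centres 4aR 9S 10aS), via ortho-quinone 30 (not isolated)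
Conditions: 2-iodoxybenzoic acid (1.3 equiv), DMF, rt; then aq. Na2S2O4, EtOAc
Reagents that add atoms: 2-iodoxybenzoic acid, O=C1OI(=O)(O)c2ccccc12
Why: Ortho-oxygenation of a phenol by a pentavalent iodine reagent; the phenol binds to iodine, oxygen is delivered within the complex to the only free ortho position (C11, as C13 is substituted) and the intermediate collapses to quinone 30. Dithionite reduces 30 in the same flask before it can tautomerize to a quinone methide, and no protecting group remains to be removed.

## Compound list

1 | isobutyronitrile | CC(C)C#N | starting material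
2 | 1-bromo-3-chloropropane | ClCCCBr | starting material
3 | 5-chloro-2,2-dimethylpentanenitrile | CC(C)(CCCCl)C#N | intermediate
4 | 5-chloro-2,2-dimethylpentanal | CC(C)(CCCCl)C=O | intermediate
5 | 2-(5-chloro-2-methylpentan-2-yl)-1,3-dioxolane | CC(C)(CCCCl)C1OCCO1 | intermediate
6 | dimethyl malonate | COC(=O)CC(=O)OC | starting material
7 | dimethyl 2-[4-(1,3-dioxolan-2-yl)-4-methylpentyl]propanedioate | COC(=O)C(CCCC(C)(C)C1OCCO1)C(=O)OC | intermediate
8 | dimethyl 2-(4,4-dimethyl-5-oxopentyl)propanedioate | COC(=O)C(CCCC(C)(C)C=O)C(=O)OC | intermediate
9 | 1-(triphenylphosphoranylidene)propan-2-one | CC(=O)C=P(c1ccccc1)(c1ccccc1)c1ccccc1 | starting material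
10 | dimethyl 2-[(5E)-4,4-dimethyl-7-oxooct-5-en-1-yl]propanedioate | COC(=O)C(CCCC(C)(C)/C=C/C(C)=O)C(=O)OC | intermediate
11 | dimethyl (2S)-3,3-dimethyl-2-(2-oxopropyl)cyclohexane-1,1-dicarboxylate | COC(=O)C1(C(=O)OC)CCCC(C)(C)[C@@H]1CC(C)=O | intermediate
12 | dimethyl (2S)-3,3-dimethyl-2-[(2-methyl-1,3-dioxolan-2-yl)methyl]cyclohexane-1,1-dicarboxylate | COC(=O)C1(C(=O)OC)CCCC(C)(C)[C@@H]1CC2(C)OCCO2 | intermediate
13 | methyl (1R,2S)-1-formyl-3,3-dimethyl-2-[(2-methyl-1,3-dioxolan-2-yl)methyl]cyclohexane-1-carboxylate (formyl trans to the side chain) | COC(=O)[C@]1(C=O)CCCC(C)(C)[C@@H]1CC2(C)OCCO2 | intermediate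
14 | methyl (1R,2S)-1-formyl-3,3-dimethyl-2-(2-oxopropyl)cyclohexane-1-carboxylate | COC(=O)[C@]1(C=O)CCCC(C)(C)[C@@H]1CC(C)=O | intermediate (not isolated)
15 | methyl (4aS,8aS)-8,8-dimethyl-2-oxo-2,5,6,7,8,8a-hexahydronaphthalene-4a(1H)-carboxylate (trans-fused A/B enone) | COC(=O)[C@]12CCCC(C)(C)[C@@H]1CC(=O)C=C2 | intermediate
16 | methyl (R)-3-hydroxy-2-methylpropanoate | OC[C@@H](C)C(=O)OC | starting material
17 | methyl (R)-3-[(tert-butyldimethylsilyl)oxy]-2-methylpropanoate | CC(C)(C)[Si](C)(C)OC[C@@H](C)C(=O)OC | intermediate
18 | (R)-3-[(tert-butyldimethylsilyl)oxy]-N-methoxy-N,2-dimethylpropanamide | CC(C)(C)[Si](C)(C)OC[C@@H](C)C(=O)N(C)OC | intermediate (not isolated)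
19 | (R)-4-[(tert-butyldimethylsilyl)oxy]-3-methylbutan-2-one | CC(C)(C)[Si](C)(C)OC[C@@H](C)C(C)=O | intermediate
20 | (R)-4-[(tert-butyldimethylsilyl)oxy]-3-methylbut-1-en-2-yl trifluoromethanesulfonate | C=C(OS(=O)(=O)C(F)(F)F)[C@H](C)CO[Si](C)(C)C(C)(C)C | intermediate
21 | (R)-2-methyl-3-{[(trifluoromethyl)sulfonyl]oxy}but-3-en-1-yl acetate | C=C(OS(=O)(=O)C(F)(F)F)[C@H](C)COC(C)=O | intermediate
22 | (S)-4-ethoxy-2-methyl-3-methylidenepent-4-en-1-yl acetate | C=C(OCC)C(=C)[C@H](C)COC(C)=O | intermediate (not isolated)
23 | (S)-2-methyl-3-methylidene-4-oxopentyl acetate | CC(=O)C(=C)[C@H](C)COC(C)=O | intermediate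
24 | (S)-4-[(tert-butyldimethylsilyl)oxy]-2-methyl-3-methylidenepent-4-en-1-yl acetate | C=C(O[Si](C)(C)C(C)(C)C)C(=C)[C@H](C)COC(C)=O | intermediate
25 | methyl (5α,8β,9β,15S)-16-acetoxy-12-[(tert-butyldimethylsilyl)oxy]-7-oxoabiet-12-en-20-oate | COC(=O)[C@]12CCCC(C)(C)[C@@H]1CC(=O)[C@H]1CC([C@H](C)COC(C)=O)=C(O[Si](C)(C)C(C)(C)C)C[C@H]12 | intermediate
26 | methyl (5α,8β,9β,15S)-16-acetoxy-7,12-dioxoabiet-13-en-20-oate | COC(=O)[C@]12CCCC(C)(C)[C@@H]1CC(=O)[C@H]1C=C([C@H](C)COC(C)=O)C(=O)C[C@H]12 | intermediate
27 | methyl (15S)-16-acetoxy-12-hydroxy-7-oxoabieta-8,11,13-trien-20-oate | COC(=O)[C@]12CCCC(C)(C)[C@@H]1CC(=O)c1cc([C@H](C)COC(C)=O)c(O)cc12 | intermediate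
28 | methyl (7β,15S)-16-acetoxy-7,12-dihydroxyabieta-8,11,13-trien-20-oate | COC(=O)[C@]12CCCC(C)(C)[C@@H]1C[C@H](O)c1cc([C@H](C)COC(C)=O)c(O)cc12 | intermediate
29 | (15S)-16-acetoxy-12-hydroxyabieta-8,11,13-trien-20,7β-olide | CC(=O)OC[C@@H](C)c1cc2c(cc1O)[C@@]13CCCC(C)(C)[C@@H]1C[C@@H]2OC3=O | intermediate
30 | (15S)-16-acetoxy-11,12-dioxoabieta-8,13-dien-20,7β-olide | CC(=O)OC[C@@H](C)C1=CC2=C(C(=O)C1=O)[C@@]13CCCC(C)(C)[C@@H]1C[C@@H]2OC3=O | intermediate (not isolated)
31 | (15S)-16-acetoxy-11,12-dihydroxyabieta-8,11,13-trien-20,7β-olide (16-acetoxycarnosol) | CC(=O)OC[C@@H](C)c1cc2c(c(O)c1O)[C@@]13CCCC(C)(C)[C@@H]1C[C@@H]2OC3=O | target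

## Step count and least certain steps

Total: 22 steps (10 to enone 15, 6 to diene 24, 6 from the cycloaddition to the target). Longest linear sequence: 16 steps (steps 1–10 and 17–22).

**Step 17 (key step).** The branched diene may be used up by protodesilylation or oligomerization faster than it bonds to the neopentyl β-carbon C9, or the reaction may stop after the first C–C bond without ring closure.

The fallback sets out from 15 and rejoins the route at 27. Enone 15 is combined under the same acid catalysis with commercial 2-(trimethylsilyloxy)buta-1,3-diene, the unbranched diene for which this reaction type is best established. This gives the silyl enol ether cycloadduct F1, which acidic work-up hydrolyses to the 7,12-dione F2. Aerobic palladium-catalysed dehydrogenation (Pd(O2CCF3)2, 2-(dimethylamino)pyridine, TsOH, O2, DMSO, 80 °C) gives the 12-hydroxy-7-oxo phenol F3. N-Bromosuccinimide brominates the less hindered ortho position C13 to give the bromophenol F4. Suzuki–Miyaura coupling (Pd(dppf)Cl2, CsF, dioxane) with the 3-acetoxyprop-1-en-2-yl pinacol boronate F5, made from propargyl acetate by copper-catalysed borylation, gives the 2-aryl allylic acetate F6. Asymmetric hydrogenation of F6 with [Ir(cod)(L)]B(ArF)4 (L a chiral phosphine–oxazoline, enantiomer chosen for 15S) gives 27. In this variant C15 is created after ring C is aromatic.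

**Step 7.** Addition to the neopentyl iminium β-carbon may be slow, so that a background ring closure through the malonate enol erodes the enantiomeric purity.

The fallback sets out from 10 and rejoins at 15. Ring closure with K2CO3 in MeOH gives the racemic keto diester F7. Ketalization with (2R,3R)-butane-2,3-diol (TsOH, benzene, reflux) gives two diastereomeric ketals, which are separated by chromatography or crystallization: the wanted (2S) ketal F8 and the unwanted (2R) ketal F9. F8 is reduced with iBu2AlH as in step 9 to the ketal aldehyde F10, and the acid treatment of step 10 releases the diol and gives 15.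

**Step 9.** Discrimination between the two diastereotopic esters may be poor, with hydride also attacking the ester cis to the side chain (which would lead to the cis-fused enone), or reduction may run on to the alcohol.

The fallback sets out from 12 and rejoins at 13. Krapcho dealkoxycarbonylation (LiCl, wet DMSO, 150 °C) gives the monoester F11 as a C10 epimer mixture. Its lithium enolate (LiN(iPr)2, THF, −78 °C) is hydroxymethylated with monomeric formaldehyde on the face anti to the C5 side chain, which allylic strain holds axial, to give the hydroxymethyl ester F12. Dess–Martin oxidation then gives 13. The stereocontrol element changes from reagent approach to a ground-state ester to enolate face selection.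

**Step 18.** β-Hydride elimination from the palladium enolate may go toward the exocyclic C15–H instead of the ring C14–H, which would destroy the C15 configuration.

The fallback sets out from 15 and rejoins at 27. Br2 in CH2Cl2 gives the 8,9-dibromide F13, and Et3N eliminates HBr to the 8-bromo enone F14. Cycloaddition with 24 under the conditions of step 17 gives the 8-bromo cycloadduct F15. DBU removes HBr to give the cyclohexadienyl silyl ether F16, which DDQ (1 equiv, rt) aromatizes by hydride loss from C9 or C11 to the aryl silyl ether F17. HF·pyridine then frees phenol 27. In this sequence no reagent is ever bound to C13.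

## Further compounds

F1 | step 17 | methyl (5α,8β,9β)-7-oxo-12-(trimethylsilyloxy)podocarp-12-en-20-oate | COC(=O)[C@]12CCCC(C)(C)[C@@H]1CC(=O)[C@H]1CC=C(O[Si](C)(C)C)C[C@H]12
F2 | step 17 | methyl (5α,8β,9β)-7,12-dioxopodocarpan-20-oate | COC(=O)[C@]12CCCC(C)(C)[C@@H]1CC(=O)[C@H]1CCC(=O)C[C@H]12
F3 | step 17 | methyl 12-hydroxy-7-oxopodocarpa-8,11,13-trien-20-oate | COC(=O)[C@]12CCCC(C)(C)[C@@H]1CC(=O)c1ccc(O)cc12
F4 | step 17 | methyl 13-bromo-12-hydroxy-7-oxopodocarpa-8,11,13-trien-20-oate | COC(=O)[C@]12CCCC(C)(C)[C@@H]1CC(=O)c1cc(Br)c(O)cc12
F5 | step 17 | 2-(4,4,5,5-tetramethyl-1,3,2-dioxaborolan-2-yl)prop-2-en-1-yl acetate | CC(=O)OCC(=C)B1OC(C)(C)C(C)(C)O1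
F6 | step 17 | methyl 13-(3-acetoxyprop-1-en-2-yl)-12-hydroxy-7-oxopodocarpa-8,11,13-trien-20-oate | COC(=O)[C@]12CCCC(C)(C)[C@@H]1CC(=O)c1cc(C(=C)COC(C)=O)c(O)cc12
F7 | step 7 | dimethyl (2RS)-3,3-dimethyl-2-(2-oxopropyl)cyclohexane-1,1-dicarboxylate | COC(=O)C1(C(=O)OC)CCCC(C)(C)C1CC(C)=O
F8 | step 7 | dimethyl (2S)-3,3-dimethyl-2-{[(4R,5R)-2,4,5-trimethyl-1,3-dioxolan-2-yl]methyl}cyclohexane-1,1-dicarboxylate | COC(=O)C1(C(=O)OC)CCCC(C)(C)[C@@H]1CC2(C)O[C@H](C)[C@@H](C)O2
F9 | step 7 | dimethyl (2R)-3,3-dimethyl-2-{[(4R,5R)-2,4,5-trimethyl-1,3-dioxolan-2-yl]methyl}cyclohexane-1,1-dicarboxylate | COC(=O)C1(C(=O)OC)CCCC(C)(C)[C@H]1CC2(C)O[C@H](C)[C@@H](C)O2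
F10 | step 7 | methyl (1R,2S)-1-formyl-3,3-dimethyl-2-{[(4R,5R)-2,4,5-trimethyl-1,3-dioxolan-2-yl]methyl}cyclohexane-1-carboxylate | COC(=O)[C@]1(C=O)CCCC(C)(C)[C@@H]1CC2(C)O[C@H](C)[C@@H](C)O2
F11 | step 9 | methyl (2R)-3,3-dimethyl-2-[(2-methyl-1,3-dioxolan-2-yl)methyl]cyclohexane-1-carboxylate (C1 epimers) | COC(=O)C1CCCC(C)(C)[C@@H]1CC2(C)OCCO2
F12 | step 9 | methyl (1R,2S)-1-(hydroxymethyl)-3,3-dimethyl-2-[(2-methyl-1,3-dioxolan-2-yl)methyl]cyclohexane-1-carboxylate | COC(=O)[C@]1(CO)CCCC(C)(C)[C@@H]1CC2(C)OCCO2
F13 | step 18 | methyl (4aS,8aS)-3,4-dibromo-8,8-dimethyl-2-oxooctahydronaphthalene-4a(2H)-carboxylate (bromine-bearing centres as formed) | COC(=O)[C@]12CCCC(C)(C)[C@@H]1CC(=O)C(Br)C2Br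
F14 | step 18 | methyl (4aR,8aS)-3-bromo-8,8-dimethyl-2-oxo-2,5,6,7,8,8a-hexahydronaphthalene-4a(1H)-carboxylate | COC(=O)[C@]12CCCC(C)(C)[C@@H]1CC(=O)C(Br)=C2
F15 | step 18 | methyl (5α,8β,9β,15S)-16-acetoxy-8-bromo-12-[(tert-butyldimethylsilyl)oxy]-7-oxoabiet-12-en-20-oate | COC(=O)[C@]12CCCC(C)(C)[C@@H]1CC(=O)[C@@]1(Br)CC([C@H](C)COC(C)=O)=C(O[Si](C)(C)C(C)(C)C)C[C@H]12
F16 | step 18 | methyl (5α,9β,15S)-16-acetoxy-12-[(tert-butyldimethylsilyl)oxy]-7-oxoabieta-8(14),12-dien-20-oate | COC(=O)[C@]12CCCC(C)(C)[C@@H]1CC(=O)C1=CC([C@H](C)COC(C)=O)=C(O[Si](C)(C)C(C)(C)C)C[C@H]12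
F17 | step 18 | methyl (15S)-16-acetoxy-12-[(tert-butyldimethylsilyl)oxy]-7-oxoabieta-8,11,13-trien-20-oate | COC(=O)[C@]12CCCC(C)(C)[C@@H]1CC(=O)c1cc([C@H](C)COC(C)=O)c(O[Si](C)(C)C(C)(C)C)cc12
A1 | alternative 1 | ring A δ-lactone with 4-methoxy-2-pyranon-6-yl on C10 and ethynyl on C7 | COc1cc(=O)oc(c1)[C@@]12CCCC(C)(C)[C@@H]1C[C@@H](C#C)OC2=O
A2 | alternative 1 | 12-methoxy tetracyclic lactone without C13 side chain and C11 oxygen | c1cc2c(cc1OC)[C@@]13CCCC(C)(C)[C@@H]1C[C@@H]2OC3=O
A3 | alternative 2 | ortho-formyl arylacetic acid with the (S)-silyloxy vinyl tether (C10 either epimer) | CC(=O)OC[C@@H](C)c1cc(C=O)c(c(OC)c1OC)C(CC[C@H](O[Si](C)(C)C(C)(C)C)C(C)(C)C=C)C(=O)O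
A4 | alternative 2 | 2-benzopyran-3-one formed from A3 | O=C1OC=C2C=C([C@H](C)COC(C)=O)C(OC)=C(OC)C2=C1CC[C@H](O[Si](C)(C)C(C)(C)C)C(C)(C)C=C
A5 | alternative 2 | 3-silyloxy carnosol dimethyl ether 16-acetate | CC(=O)OC[C@@H](C)c1cc2c(c(OC)c1OC)[C@@]13CC[C@H](O[Si](C)(C)C(C)(C)C)C(C)(C)[C@@H]1C[C@@H]2OC3=O
A6 | alternative 3 | 4-allyl-1-[(E)-3,3-dimethylpenta-1,4-dienyl]isochroman-3-one with the benzyl-protected side chain (C10 either epimer) | c1ccccc1COC[C@@H](C)c1cc2c(c(OC)c1OC)C(CC=C)C(=O)O[C@H]2/C=C/C(C)(C)C=C
A7 | alternative 3 | tert-butyldimethylsilyl ketene acetal of A6 | c1ccccc1COC[C@@H](C)c1cc2c(c(OC)c1OC)C(CC=C)=C(O[Si](C)(C)C(C)(C)C)O[C@H]2/C=C/C(C)(C)C=C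
A8 | alternative 3 | 1,2-dihydronaphthalene acid with allyl on C10 and 2-methylbut-3-en-2-yl on C5 | c1ccccc1COC[C@@H](C)c1cc2c(c(OC)c1OC)[C@](CC=C)(C(=O)O)[C@H](C(C)(C)C=C)C=C2
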